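The flavonol is cut through ring C: C4 is a lone carbonyl carbon held between C4a of ring A and the C3=C2 unit, and O1 sits on ring A next to C4a. A palladium-catalysed carbonylative alkyne coupling with ensuing oxa-Michael closure therefore joins an ortho-iodophenol, carbon monoxide and an arylacetylene, making C4a–C4, C4–C3 and O1–C2 and closing ring C in one operation. The iodide partner is 2-iodo-3,5-bis(benzyloxy)phenol, used as its acetate to tame the electron-rich, doubly ortho-substituted C–I bond; the alkyne carries O4' as a triisopropylsilyl ether. C3 oxygenation, debenzylation, chelation-controlled sulfation of O3 and O7, and desilylation then finish the target.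

Key step: step 6

Remark: sulfate monoesters are drawn as free acids, as in the target; they would be handled as pyridinium, tetrabutylammonium or potassium salts and brought to the acid form on an H+-form cation-exchange resin, which is treated as work-up.

Step 1
Reactants: 1 4-iodophenol
Product: 2 (4-iodophenoxy)triisopropylsilane
Conditions: TIPSCl, imidazole, DMF, rt
Reagents that add atoms: triisopropylsilyl chloride, CC(C)[Si](Cl)(C(C)C)C(C)C
Why: Imidazole-promoted O-silylation of an unhindered phenol is routine, and the bulky silyl ether is chosen because it should outlast amine, carbonate, hydrogenation and sulfation conditions yet fall to fluoride at the end.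

Step 2
Reactants: 2 (4-iodophenoxy)triisopropylsilane; 3 trimethylsilylacetylene
Product: 4 triisopropyl{4-[(trimethylsilyl)ethynyl]phenoxy}silane
Conditions: PdCl2(PPh3)2 (2 mol%), CuI (4 mol%), Et3N, THF, rt
Reagents that add atoms: none
Why: Sonogashira coupling of an aryl iodide with a silyl-capped terminal alkyne runs at room temperature and leaves the aryl silyl ether untouched.

Step 3
Reactants: 4 triisopropyl{4-[(trimethylsilyl)ethynyl]phenoxy}silane
Product: 5 4-(triisopropylsilyloxy)phenylacetylene
Conditions: K2CO3 (0.2 equiv), MeOH/THF, 0 °C → rt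
Reagents that add atoms: none
Why: Base-catalysed methanolysis of the alkynyl C–Si bond (protodesilylation) is much faster at the small trimethylsilyl group than attack on the hindered triisopropylsilyl aryl ether, so only the alkyne terminus should be unmasked.

Step 4
Reactants: 6 3,5-bis(benzyloxy)phenol
Product: 7 2-iodo-3,5-bis(benzyloxy)phenol
Conditions: NIS (1.0 equiv), CH2Cl2, −40 → 0 °C, dark
Reagents that add atoms: N-iodosuccinimide, O=C1CCC(=O)N1I
Why: Electrophilic aromatic iodination of the phloroglucinol-type ring should favour C2, one of two equivalent positions ortho to the hydroxyl and less crowded than C4 between the two benzyloxy groups; the minor 4-iodo isomer and any di-iodide would be removed by chromatography at this stage.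

Step 5
Reactants: 7 2-iodo-3,5-bis(benzyloxy)phenol
Product: 8 2-iodo-3,5-bis(benzyloxy)phenyl acetate
Conditions: Ac2O, pyridine, DMAP (cat.), CH2Cl2, 0 °C → rt
Reagents that add atoms: acetic anhydride, CC(=O)OC(C)=O
Why: DMAP-catalysed O-acetylation masks the phenol as an ester that the amine of the next step removes in the flask, so that no phenoxide is present while palladium engages the hindered C–I bond.

Step 6
Reactants: 8 2-iodo-3,5-bis(benzyloxy)phenyl acetate; 9 carbon monoxide; 5 4-(triisopropylsilyloxy)phenylacetylene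
Product: 12 5,7-di-O-benzyl-4'-O-(triisopropylsilyl)apigenin, via acetoxy ynone 10 (not isolated), via hydroxy enaminone 11 (not isolated)
Conditions: PdCl2(PPh3)2 (5 mol%), dppp, thiourea, DBU, Et2NH, CO (1 atm), 40 °C
Reagents that add atoms: none
Why: Zerovalent palladium generated in situ from PdCl2(PPh3)2 inserts into the C–I bond of 8, CO insertion gives an aroyl complex of divalent palladium, and amine-assisted alkynyl transfer from 5 followed by reductive elimination forms C4a–C4 and C4–C3 in ynone 10. Diethylamine then adds to the ynone in conjugate fashion and cleaves the aryl acetate as N,N-diethylacetamide to give enaminone 11, whose phenol attacks C2 and expels the amine, forming O1–C2. The closest known reaction type is the carbonylative Sonogashira annulation of ortho-iodophenols and their acetates with terminal alkynes to flavones. Ring C closes by 6-endo-trig addition–elimination, and no stereocenter is formed. The step needs carbonylative rather than direct coupling, which the two ortho oxygen substituents (slow direct alkynyl transfer, ready CO insertion) and the acetate mask (no phenoxide to drive benzofuran formation, a less electron-rich ring for oxidative addition) should secure; it also needs flavone rather than aurone closure, which the enaminone secures because only C2 remains electrophilic.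

Step 7
Reactants: 12 5,7-di-O-benzyl-4'-O-(triisopropylsilyl)apigenin
Product: 14 5,7-di-O-benzyl-4'-O-(triisopropylsilyl)kaempferol, via flavone 2,3-epoxide 13 (not isolated)
Conditions: DMDO, acetone/CH2Cl2, 0 °C; then p-TsOH (cat.), CH2Cl2, rt
Reagents that add atoms: dimethyldioxirane, CC1(C)OO1
Why: Dioxirane epoxidation of the C2=C3 enol-ether bond of a 5-O-alkylated flavone, followed by acid-catalysed oxirane opening at C2 (cation stabilised by O1 and the aryl group) and loss of H3, should give the 3-hydroxyflavone, the two transient stereocenters of racemic 13 being erased on re-aromatisation.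

Step 8
Reactants: 14 5,7-di-O-benzyl-4'-O-(triisopropylsilyl)kaempferol
Product: 15 4'-O-(triisopropylsilyl)kaempferol
Conditions: H2 (1 atm), Pd/C (10%), EtOAc/THF, rt
Reagents that add atoms: none
Why: Catalytic hydrogenolysis cleaves both aryl benzyl ethers under neutral conditions that should not touch the silyl ether or the pyranone C2=C3 bond.

Step 9
Reactants: 15 4'-O-(triisopropylsilyl)kaempferol
Product: 16 4'-O-(triisopropylsilyl)kaempferol 3,7-di-O-sulfate
Conditions: SO3·pyridine (5 equiv), pyridine, rt → 40 °C
Reagents that add atoms: sulfur trioxide–pyridine complex, O=S(=O)([O-])[n+]1ccccc1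
Why: O-sulfation with an SO3–amine complex should take the acidic, unhindered 7-OH first and the 3-OH with excess reagent, while the 5-OH, locked in a strong hydrogen bond to the C4 carbonyl, is the least reactive hydroxyl of a flavonol and O4' is silylated.

Step 10
Reactants: 16 4'-O-(triisopropylsilyl)kaempferol 3,7-di-O-sulfate
Product: 17 kaempferol 3,7-di-O-sulfate
Conditions: TBAF, AcOH, THF, 0 °C → rt
Reagents that add atoms: none
Why: Fluoride-induced cleavage of the aryl silyl ether is fast, and buffering with acetic acid should keep the sulfate monoesters intact and avoid exposing the flavonol as an air-sensitive phenoxide.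

Compound list
1 | 4-iodophenol | Oc1ccc(I)cc1 | starting material
2 | (4-iodophenoxy)triisopropylsilane | CC(C)[Si](Oc1ccc(I)cc1)(C(C)C)C(C)C | intermediate
3 | trimethylsilylacetylene | C#C[Si](C)(C)C | starting material
4 | triisopropyl{4-[(trimethylsilyl)ethynyl]phenoxy}silane | CC(C)[Si](Oc1ccc(C#C[Si](C)(C)C)cc1)(C(C)C)C(C)C | intermediate
5 | 4-(triisopropylsilyloxy)phenylacetylene | C#Cc1ccc(O[Si](C(C)C)(C(C)C)C(C)C)cc1 | intermediate
6 | 3,5-bis(benzyloxy)phenol | Oc1cc(OCc2ccccc2)cc(OCc2ccccc2)c1 | starting material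
7 | 2-iodo-3,5-bis(benzyloxy)phenol | Oc1cc(OCc2ccccc2)cc(OCc2ccccc2)c1I | intermediate
8 | 2-iodo-3,5-bis(benzyloxy)phenyl acetate | CC(=O)Oc1cc(OCc2ccccc2)cc(OCc2ccccc2)c1I | intermediate
9 | carbon monoxide | [C-]#[O+] | starting material
10 | 3,5-bis(benzyloxy)-2-{3-[4-(triisopropylsilyloxy)phenyl]prop-2-ynoyl}phenyl acetate (acetoxy ynone, not isolated) | CC(=O)Oc1cc(OCc2ccccc2)cc(OCc2ccccc2)c1C(=O)C#Cc1ccc(O[Si](C(C)C)(C(C)C)C(C)C)cc1 | intermediate
11 | 1-[2,4-bis(benzyloxy)-6-hydroxyphenyl]-3-(diethylamino)-3-[4-(triisopropylsilyloxy)phenyl]prop-2-en-1-one (hydroxy enaminone, not isolated; E isomer drawn, the push–pull alkene equilibrates) | CCN(CC)/C(=C/C(=O)c1c(O)cc(OCc2ccccc2)cc1OCc1ccccc1)c1ccc(O[Si](C(C)C)(C(C)C)C(C)C)cc1 | intermediate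
12 | 5,7-di-O-benzyl-4'-O-(triisopropylsilyl)apigenin; 5,7-bis(benzyloxy)-2-[4-(triisopropylsilyloxy)phenyl]-4H-chromen-4-one | O=c1cc(-c2ccc(O[Si](C(C)C)(C(C)C)C(C)C)cc2)oc2cc(OCc3ccccc3)cc(OCc3ccccc3)c12 | intermediate
13 | 2,3-epoxide of 12 (cis-fused oxirane across C2–C3, racemic, one enantiomer drawn; not isolated) | O=C1[C@H]2O[C@@]2(c2ccc(O[Si](C(C)C)(C(C)C)C(C)C)cc2)Oc2cc(OCc3ccccc3)cc(OCc3ccccc3)c12 | intermediate
14 | 5,7-di-O-benzyl-4'-O-(triisopropylsilyl)kaempferol; 5,7-bis(benzyloxy)-3-hydroxy-2-[4-(triisopropylsilyloxy)phenyl]-4H-chromen-4-one | O=c1c(O)c(-c2ccc(O[Si](C(C)C)(C(C)C)C(C)C)cc2)oc2cc(OCc3ccccc3)cc(OCc3ccccc3)c12 | intermediate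
15 | 4'-O-(triisopropylsilyl)kaempferol; 3,5,7-trihydroxy-2-[4-(triisopropylsilyloxy)phenyl]-4H-chromen-4-one | O=c1c(O)c(-c2ccc(O[Si](C(C)C)(C(C)C)C(C)C)cc2)oc2cc(O)cc(O)c12 | intermediate
16 | 4'-O-(triisopropylsilyl)kaempferol 3,7-di-O-sulfate; 5-hydroxy-4-oxo-2-[4-(triisopropylsilyloxy)phenyl]-4H-chromene-3,7-diyl bis(hydrogen sulfate) | O=c1c(OS(=O)(=O)O)c(-c2ccc(O[Si](C(C)C)(C(C)C)C(C)C)cc2)oc2cc(OS(=O)(=O)O)cc(O)c12 | intermediate
17 | kaempferol 3,7-di-O-sulfate; 5-hydroxy-2-(4-hydroxyphenyl)-4-oxo-4H-chromene-3,7-diyl bis(hydrogen sulfate) | O=c1c(OS(=O)(=O)O)c(-c2ccc(O)cc2)oc2cc(OS(=O)(=O)O)cc(O)c12 | target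

Total step count: 10 steps.
Longest linear sequence: 8 steps (steps 1, 2, 3, 6, 7, 8, 9, 10, from 4-iodophenol). The ring A branch (steps 4, 5) joins at step 6.

Steps most likely to fail

1. Step 6. Oxidative addition into the electron-rich C–I bond flanked by two oxygen substituents may be sluggish. Direct, non-carbonylative coupling followed by cyclisation to a 2-arylbenzofuran may compete. The silyl ether may be partly lost to DBU. Fallback, from 5 and 7, returning at 12: the future C4 is attached to the alkyne as a formyl carbon instead of being delivered as CO. Alkyne 5 would be deprotonated with n-BuLi (THF, −78 °C) and formylated with DMF to give 3-[4-(triisopropylsilyloxy)phenyl]prop-2-ynal F1. Phenol 7 would be protected with MOMCl and i-Pr2NEt as 1,5-bis(benzyloxy)-2-iodo-3-(methoxymethoxy)benzene F2. Iodine–magnesium exchange on F2 with i-PrMgCl·LiCl (THF, 0 °C) and 1,2-addition of the arylmagnesium species to F1 would give racemic 1-[2,4-bis(benzyloxy)-6-(methoxymethoxy)phenyl]-3-[4-(triisopropylsilyloxy)phenyl]prop-2-yn-1-ol F3. Oxidation with MnO2 (CH2Cl2, rt) would give 1-[2,4-bis(benzyloxy)-6-(methoxymethoxy)phenyl]-3-[4-(triisopropylsilyloxy)phenyl]prop-2-yn-1-one F4. Dilute HCl in MeOH/THF would remove the acetal to give 1-[2,4-bis(benzyloxy)-6-hydroxyphenyl]-3-[4-(triisopropylsilyloxy)phenyl]prop-2-yn-1-one F5, and Et2NH in EtOH would close ring C through the enaminone to 12.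

2. Step 4. Iodination may occur at C4 between the two benzyloxy groups instead of ortho to the hydroxyl, and over-iodination may erode the material balance. Fallback, from 6, returning at 7: the position is fixed by directed metalation instead of electrophilic substitution. Phenol 6 would be carbamoylated (ClCONEt2, NaH, THF) to 3,5-bis(benzyloxy)phenyl N,N-diethylcarbamate F6. Directed ortho-lithiation (s-BuLi, TMEDA, THF, −78 °C) should place lithium at the site flanked by the carbamate and a benzyloxy group. The temperature is held at −78 °C to avoid anionic Fries rearrangement and benzylic deprotonation. Quenching with I2 would give 3,5-bis(benzyloxy)-2-iodophenyl N,N-diethylcarbamate F7. Hydrolysis (NaOH, EtOH, reflux) would return 7.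

3. Step 9. Sulfation of the hydrogen-bonded 3-OH may stall, while forcing conditions may begin to sulfate O5, giving charged regioisomers that are hard to separate. Fallback, from 14, returning at 16: the two sulfates are installed one at a time around the debenzylation. In 14 the only free hydroxyl is O3, so SO3·pyridine in pyridine at 50 °C can be pushed to completion to give 5,7-di-O-benzyl-4'-O-(triisopropylsilyl)kaempferol 3-O-sulfate F8. Hydrogenolysis of its salt (H2, Pd/C (10%), MeOH/THF) would give 4'-O-(triisopropylsilyl)kaempferol 3-O-sulfate F9. A slight excess of SO3·pyridine at 0 °C → rt should then sulfate only the free, most acidic 7-OH and rejoin the route at 16.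

Further compounds
F1 | step 6 | 3-[4-(triisopropylsilyloxy)phenyl]prop-2-ynal | O=CC#Cc1ccc(O[Si](C(C)C)(C(C)C)C(C)C)cc1
F2 | step 6 | 1,5-bis(benzyloxy)-2-iodo-3-(methoxymethoxy)benzene | COCOc1cc(OCc2ccccc2)cc(OCc2ccccc2)c1I
F3 | step 6 | 1-[2,4-bis(benzyloxy)-6-(methoxymethoxy)phenyl]-3-[4-(triisopropylsilyloxy)phenyl]prop-2-yn-1-ol (racemic) | COCOc1cc(OCc2ccccc2)cc(OCc2ccccc2)c1C(O)C#Cc1ccc(O[Si](C(C)C)(C(C)C)C(C)C)cc1
F4 | step 6 | 1-[2,4-bis(benzyloxy)-6-(methoxymethoxy)phenyl]-3-[4-(triisopropylsilyloxy)phenyl]prop-2-yn-1-one | COCOc1cc(OCc2ccccc2)cc(OCc2ccccc2)c1C(=O)C#Cc1ccc(O[Si](C(C)C)(C(C)C)C(C)C)cc1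
F5 | step 6 | 1-[2,4-bis(benzyloxy)-6-hydroxyphenyl]-3-[4-(triisopropylsilyloxy)phenyl]prop-2-yn-1-one | Oc1cc(OCc2ccccc2)cc(OCc2ccccc2)c1C(=O)C#Cc1ccc(O[Si](C(C)C)(C(C)C)C(C)C)cc1
F6 | step 4 | 3,5-bis(benzyloxy)phenyl N,N-diethylcarbamate | CCN(CC)C(=O)Oc1cc(OCc2ccccc2)cc(OCc2ccccc2)c1
F7 | step 4 | 3,5-bis(benzyloxy)-2-iodophenyl N,N-diethylcarbamate | CCN(CC)C(=O)Oc1cc(OCc2ccccc2)cc(OCc2ccccc2)c1I
F8 | step 9 | 5,7-di-O-benzyl-4'-O-(triisopropylsilyl)kaempferol 3-O-sulfate | O=c1c(OS(=O)(=O)O)c(-c2ccc(O[Si](C(C)C)(C(C)C)C(C)C)cc2)oc2cc(OCc3ccccc3)cc(OCc3ccccc3)c12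
F9 | step 9 | 4'-O-(triisopropylsilyl)kaempferol 3-O-sulfate | O=c1c(OS(=O)(=O)O)c(-c2ccc(O[Si](C(C)C)(C(C)C)C(C)C)cc2)oc2cc(O)cc(O)c12
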